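**Retrosynthetic overview**

1. Target 10 comes from the tri-O-benzyl lactone 9 by hydrogenolysis; no skeletal change.
2. Lactone 9 is cut at C4–C4a and O1–C2 in one catalytic enantioselective [3+3] annulation. The C–H/OH pair of the acylphloroglucinol ring (future C4a and C8a–O1) is the C,O-dinucleophile; the p-coumaroyl C2–C3–C4 unit comes from enal 7 as a chiral α,β-unsaturated acyl azolium. The same step sets C4, the diarylmethine carrying the 4-hydroxyphenyl group.
3. Phenol 5 comes from dihydrochalcone 4 by bis-O-benzylation that leaves only the ketone-chelated OH free, and 4 from phloroglucinol 1 and nitrile 2 by Hoesch acylation. The acyl group is thus fixed at the future C8 before the lactone exists, so a C6/C8 acylation problem never arises.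
4. Enal 7 comes from aldehyde 6 by a two-carbon Wittig homologation.
5. Ring order: both benzene rings are bought; the only ring made is the dihydropyran-2-one, closed in the key step.

Key step: step 4

Assumption: the (5aS,10bR) N-mesityl aminoindanol triazolium is taken to direct attack to the Si face of Cβ (indane shielding the other face of the acyl azolium conformer with C=O syn to C10b–H), which gives (4S). This sense is a model-based assignment, not a verified one; should the first run give the (4R) lactone, the commercial (5aR,10bS) antipode would be used with no other change.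

**Route**

Step 1
Reactants: 1 benzene-1,3,5-triol (phloroglucinol); 2 3-phenylpropanenitrile
Product: 4 3-phenyl-1-(2,4,6-trihydroxyphenyl)propan-1-one, via ketiminium chloride 3 (not isolated)
Conditions: ZnCl2 (0.3 equiv), HCl (g), Et2O, 0 °C to 5 °C; then H2O, reflux
Reagents that add atoms: water, O
Why: Hoesch acylation: the nitrilium species from 2 and HCl/ZnCl2 attacks the very electron-rich phloroglucinol once (the iminium deactivates the ring against a second attack), and the ketiminium salt 3 is hydrolysed to the ketone on heating in water.

Step 2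
Reactants: 4 3-phenyl-1-(2,4,6-trihydroxyphenyl)propan-1-one
Product: 5 1-[2,4-bis(benzyloxy)-6-hydroxyphenyl]-3-phenylpropan-1-one
Conditions: BnBr (2.05 equiv), K2CO3 (2.2 equiv), DMF, 0 °C to 25 °C
Reagents that add atoms: benzyl bromide, BrCc1ccccc1
Why: Williamson etherification: the OH para to the ketone and one of the two equivalent ortho OH groups should be benzylated, while the last OH is held in a six-membered hydrogen bond to the C=O and stays free, as is usual for phloroacylophenones.

Step 3
Reactants: 6 4-(benzyloxy)benzaldehyde
Product: 7 (2E)-3-[4-(benzyloxy)phenyl]prop-2-enal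
Conditions: Ph3P=CHCHO (1.05 equiv), toluene, 80 °C
Reagents that add atoms: (triphenylphosphoranylidene)acetaldehyde, O=CC=P(c1ccccc1)(c1ccccc1)c1ccccc1
Why: Wittig reaction of a stabilised formyl ylide with an aromatic aldehyde should give the (E)-cinnamaldehyde, and the near-stoichiometric ylide limits over-homologation to the dienal.

Step 4
Reactants: 5 1-[2,4-bis(benzyloxy)-6-hydroxyphenyl]-3-phenylpropan-1-one; 7 (2E)-3-[4-(benzyloxy)phenyl]prop-2-enal
Product: 9 (4S)-5,7-bis(benzyloxy)-4-[4-(benzyloxy)phenyl]-8-(3-phenylpropanoyl)-3,4-dihydro-2H-chromen-2-one, via unsaturated acyl azolium 8 (not isolated)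
Conditions: (5aS,10bR)-2-mesityl-5a,10b-dihydro-4H,6H-indeno[2,1-b][1,2,4]triazolo[4,3-d][1,4]oxazin-2-ium chloride (10 mol %), DBU (20 mol %), 3,3',5,5'-tetra-tert-butyldiphenoquinone (1.2 equiv), 7 (1.2 equiv), 4 Å MS, toluene, 25 °C
Reagents that add atoms: none
Why: Proposed new method: carbene addition to enal 7 and oxidation of the Breslow intermediate by the diphenoquinone give the α,β-unsaturated acyl azolium 8 (a laboratory stand-in for p-coumaroyl-CoA); the phenoxide of 5 adds to its carbonyl, the hemiacetal undergoes a Coates–Claisen [3,3] shift that joins the ring carbon ortho to the free OH to Cβ (bond C4–C4a, net Michael addition), and after rearomatisation the same oxygen is acylated by the regenerated acyl azolium (bond O1–C2) and releases the carbene. The closest known reaction type is the carbene-catalysed enantioselective [3+3] annulation of unsaturated acyl azoliums (from ynals, 2-bromoenals or enals plus this oxidant) with 2-naphthols, kojic acids and 1,3-dicarbonyls, which gives 4-substituted dihydropyranones and benzo-fused dihydrocoumarins; new here is an intramolecularly hydrogen-bonded ortho-acylphenol of the phloroglucinol diether type as the C,O-dinucleophile. The one ring formed, the dihydropyran-2-one, closes by 6-exo-trig addition–elimination of the phenoxide at the acyl azolium carbonyl. The one new stereocentre, C4, is under catalyst control: the indane of the (5aS,10bR) triazolium blocks one face of the s-cis acyl azolium so that the aryl carbon reaches the Si face of Cβ, which corresponds to (4S). The step needs C–C bond formation to win over O-acylation and needs one regiochemistry: O-acylation is not a dead end because the aryl ester of so acidic a phenol can be re-opened by the carbene, the oxygen-tethered [3,3] pathway can reach only the carbon next to the single free OH, and with the other two oxygens benzylated only the O1 lactone (the 8-acyl isomer) can close.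

Step 5
Reactants: 9 (4S)-5,7-bis(benzyloxy)-4-[4-(benzyloxy)phenyl]-8-(3-phenylpropanoyl)-3,4-dihydro-2H-chromen-2-one
Product: 10 (4S)-5,7-dihydroxy-4-(4-hydroxyphenyl)-8-(3-phenylpropanoyl)-3,4-dihydro-2H-chromen-2-one
Conditions: H2 (1 atm), 10% Pd/C, EtOAc–THF (no alcohol), 25 °C
Reagents that add atoms: none
Why: Heterogeneous hydrogenolysis should cleave the three aryl benzyl ethers under neutral, non-nucleophilic conditions that leave the aryl lactone (no alcoholysis or relactonisation onto the 5-OH), the chelated aryl ketone and the non-epimerisable C4 diarylmethine untouched.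

**Compound list**

1 | benzene-1,3,5-triol (phloroglucinol) | Oc1cc(O)cc(O)c1 | starting material
2 | 3-phenylpropanenitrile | N#CCCc1ccccc1 | starting material
3 | 3-phenyl-1-(2,4,6-trihydroxyphenyl)propan-1-iminium chloride | [Cl-].[NH2+]=C(CCc1ccccc1)c1c(O)cc(O)cc1O | intermediate (not isolated)
4 | 3-phenyl-1-(2,4,6-trihydroxyphenyl)propan-1-one (2',4',6'-trihydroxydihydrochalcone) | O=C(CCc1ccccc1)c1c(O)cc(O)cc1O | intermediate
5 | 1-[2,4-bis(benzyloxy)-6-hydroxyphenyl]-3-phenylpropan-1-one | O=C(CCc1ccccc1)c1c(O)cc(OCc2ccccc2)cc1OCc1ccccc1 | intermediate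
6 | 4-(benzyloxy)benzaldehyde | O=Cc1ccc(OCc2ccccc2)cc1 | starting material
7 | (2E)-3-[4-(benzyloxy)phenyl]prop-2-enal | O=C/C=C/c1ccc(OCc2ccccc2)cc1 | intermediate
8 | (5aS,10bR)-1-{(2E)-3-[4-(benzyloxy)phenyl]prop-2-enoyl}-2-mesityl-5a,10b-dihydro-4H,6H-indeno[2,1-b][1,2,4]triazolo[4,3-d][1,4]oxazin-2-ium (unsaturated acyl azolium, cation) | O=C(/C=C/c1ccc(OCc2ccccc2)cc1)c1n2[C@@H]3c4ccccc4C[C@@H]3OCc2n[n+]1-c1c(C)cc(C)cc1C | intermediate (not isolated)
9 | (4S)-5,7-bis(benzyloxy)-4-[4-(benzyloxy)phenyl]-8-(3-phenylpropanoyl)-3,4-dihydro-2H-chromen-2-one | O=C1C[C@@H](c2ccc(OCc3ccccc3)cc2)c2c(OCc3ccccc3)cc(OCc3ccccc3)c(C(=O)CCc3ccccc3)c2O1 | intermediate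
10 | (4S)-5,7-dihydroxy-4-(4-hydroxyphenyl)-8-(3-phenylpropanoyl)-3,4-dihydro-2H-chromen-2-one | O=C1C[C@@H](c2ccc(O)cc2)c2c(O)cc(O)c(C(=O)CCc3ccccc3)c2O1 | target

**Step count**

Total steps: 5. Longest linear sequence: 4 steps (steps 1, 2, 4, 5); step 3 is a one-step side branch.

**Steps most likely to fail**

Step 4 (bears the label). What may go wrong:
- The hydrogen-bonded, acyl-deactivated phenoxide of 5 may be acylated at oxygen without onward C–C bond formation.
- The [3,3] shift onto the hindered ring carbon may be too slow against the electron-rich acyl azolium.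
- The catalyst may discriminate poorly between the two faces of Cβ.

The fallback uses known chemistry and sets C4 by forming the C4–aryl bond instead of C4–C4a. It sets out from 5. Ortho-formylation of the magnesium phenoxide (MgCl2, Et3N, paraformaldehyde, MeCN, reflux) should give 4,6-bis(benzyloxy)-2-hydroxy-3-(3-phenylpropanoyl)benzaldehyde F1. Wittig olefination with ethyl (triphenylphosphoranylidene)acetate in N,N-diethylaniline at reflux should pass through ethyl (2E)-3-[4,6-bis(benzyloxy)-2-hydroxy-3-(3-phenylpropanoyl)phenyl]prop-2-enoate F2 (not isolated; thermal E/Z isomerisation and lactonisation) to 5,7-bis(benzyloxy)-8-(3-phenylpropanoyl)-2H-chromen-2-one F3. Rhodium-catalysed asymmetric 1,4-addition of [4-(benzyloxy)phenyl]boronic acid to this coumarin (Rh(acac)(C2H4)2, (S)-SEGPHOS, dioxane–H2O, 60 °C; Hayashi–Miyaura addition) should then deliver the aryl group to C4 and come back to the route at 9. The (S) ligand is chosen as the antipode of the one recalled to give (R)-4-arylchroman-2-ones in this reaction; this assignment would be checked on the first run.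

Step 2. What may go wrong: statistical under- and over-alkylation, leaving mono-, di- and tri-ethers that are hard to separate. The fallback replaces selective protection by exhaustive protection and selective deprotection. It sets out from 4. Full benzylation (BnBr 3.5 equiv, K2CO3, DMF, 60 °C) should give 3-phenyl-1-[2,4,6-tris(benzyloxy)phenyl]propan-1-one F4. Chelation-directed cleavage of one ether ortho to the ketone (BCl3 1.1 equiv, CH2Cl2, −78 °C) should then free a single OH and come back to the route at 5.

Step 5. What may go wrong: over-reduction of the aryl ketone on palladium, or stalling at the hindered 5-O-benzyl ether next to the C4 aryl group. The fallback is non-reductive. It sets out from 9 and uses Lewis-acid ether cleavage with a cation scavenger (BCl3 6 equiv, pentamethylbenzene 9 equiv, CH2Cl2, −78 °C, then aqueous work-up). This should remove all three benzyl groups without touching the ketone, lactone or C4, and comes back to the route at 10; no new compound arises (F0).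

**Further compounds**

F1 | step 4 | 4,6-bis(benzyloxy)-2-hydroxy-3-(3-phenylpropanoyl)benzaldehyde | O=Cc1c(O)c(C(=O)CCc2ccccc2)c(OCc2ccccc2)cc1OCc1ccccc1
F2 | step 4 | ethyl (2E)-3-[4,6-bis(benzyloxy)-2-hydroxy-3-(3-phenylpropanoyl)phenyl]prop-2-enoate | CCOC(=O)/C=C/c1c(O)c(C(=O)CCc2ccccc2)c(OCc2ccccc2)cc1OCc1ccccc1
F3 | step 4 | 5,7-bis(benzyloxy)-8-(3-phenylpropanoyl)-2H-chromen-2-one | O=C1C=Cc2c(OCc3ccccc3)cc(OCc3ccccc3)c(C(=O)CCc3ccccc3)c2O1
F4 | step 2 | 3-phenyl-1-[2,4,6-tris(benzyloxy)phenyl]propan-1-one | O=C(CCc1ccccc1)c1c(OCc2ccccc2)cc(OCc2ccccc2)cc1OCc1ccccc1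
F0 | step 5 | none | none
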